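The cyclohexane is cut at C1–C2 and C1–C6. Ring carbons C2–C6 with O3, O4 and O5 are taken intact from D-arabinitol, and C1 with O1 and the carboxyl carbon comes from tert-butyl glycolate. Because O1 and O3 are cis and 1,3-diaxial on the quinate ring, one diisopropylsilyl group can link the glycolate oxygen to O3 in an arabinitol 1,5-diiodide whose O4/O5 pair is a trans-acetonide. Double deprotonation then makes the tethered enolate alkylate both iodides in one operation, closing the dioxasilinane and the carbocycle and fixing the quaternary C1. Acetonide removal, O5 caffeoylation, O4 malonylation and global deprotection finish the synthesis.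

Key step: step 5

Remark: the ring is numbered as in quinic acid (C1 bears the carboxyl group; O1, O3 and O4 on one face, O5 on the other), so the target is read as 5-O-caffeoyl-4-O-malonylquinic acid with free 1-OH and 3-OH, and arabinitol C1–C5 become ring C6–C2.

Step 1
Reactants: 1 D-arabinitol
Product: 2 1,5-di-O-(p-tolylsulfonyl)-D-arabinitol
Conditions: TsCl (2.1 equiv), pyridine, −20 → 0 °C
Reagents that add atoms: p-toluenesulfonyl chloride, Cc1ccc(cc1)S(=O)(=O)Cl
Why: O-Sulfonylation is much faster at the two unhindered primary hydroxyls than at the three secondary ones, so about two equivalents of TsCl at low temperature should give mainly the 1,5-ditosylate, which is taken on cold and without delay so that 5-exo cyclisation to an anhydropentitol does not intervene; no stereocentre is touched.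

Step 2
Reactants: 2 1,5-di-O-(p-tolylsulfonyl)-D-arabinitol
Product: 3 2,3-O-isopropylidene-1,5-di-O-(p-tolylsulfonyl)-D-arabinitol
Conditions: Me2C(OMe)2, acetone, camphorsulfonic acid (cat.), rt, equilibration; Et3N quench
Reagents that add atoms: 2,2-dimethoxypropane, COC(C)(C)OC
Why: Acid-catalysed acetonide formation under equilibrating conditions should settle on the trans-4,5-disubstituted dioxolane of the threo O2/O3 pair, which is more stable than the cis-dioxolane of the erythro O3/O4 pair or a 1,3-dioxane with an axial methyl group, and leaves O4–H free; all stereocentres are carried over unchanged.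

Step 3
Reactants: 3 2,3-O-isopropylidene-1,5-di-O-(p-tolylsulfonyl)-D-arabinitol
Product: 4 1,5-dideoxy-1,5-diiodo-2,3-O-isopropylidene-D-arabinitol
Conditions: NaI (6 equiv), butanone, 80 °C
Reagents that add atoms: NaI, [Na+].[I-]
Why: Finkelstein reaction: iodide displaces both primary tosylates by SN2 at carbons that are not stereocentres, precipitation of the sulfonate salt drives the exchange, and the trans-dioxolane keeps O4 from closing a tetrahydrofuran onto C1 because that ring fusion would be a trans-bicyclo[3.3.0] system.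

Step 4
Reactants: 4 1,5-dideoxy-1,5-diiodo-2,3-O-isopropylidene-D-arabinitol; 5 tert-butyl glycolate
Product: 7 4-O-{[2-(tert-butoxy)-2-oxoethoxy]diisopropylsilyl}-1,5-dideoxy-1,5-diiodo-2,3-O-isopropylidene-D-arabinitol, via chlorosilyl ether 6 (not isolated)
Conditions: iPr2SiCl2 (1.1 equiv), imidazole (3 equiv), CH2Cl2/DMF, 0 °C → rt; then 5 (1.3 equiv), rt
Reagents that add atoms: dichlorodiisopropylsilane, CC(C)[Si](Cl)(Cl)C(C)C
Why: Stepwise nucleophilic substitution at silicon (silyl ether formation): the hindered secondary O4–H displaces only one chloride of iPr2SiCl2, and the primary hydroxyl of 5 then displaces the second, which gives the mixed dialkoxysilane without touching the iodides or any stereocentre.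

Step 5
Reactants: 7 4-O-{[2-(tert-butoxy)-2-oxoethoxy]diisopropylsilyl}-1,5-dideoxy-1,5-diiodo-2,3-O-isopropylidene-D-arabinitol
Product: 9 tert-butyl 1,3-O-(diisopropylsilylene)-4,5-O-isopropylidenequinate, via monocyclic dioxasilinane 8 (not isolated)
Conditions: KN(SiMe3)2 (2.5 equiv), THF (0.005 M), 7 added slowly at −78 °C, then −78 → 0 °C
Reagents that add atoms: none
Why: Proposed new method: KN(SiMe3)2 deprotonates the glycolate CH2 to the potassium α-silyloxy ester enolate, which displaces the C2 iodide in a 6-(enolexo)-exo-tet SN2 closure to give the 1,3,2-dioxasilinane 8, and a second equivalent of base regenerates an enolate at the now tertiary C1, which displaces the C6 iodide in a second 6-(enolexo)-exo-tet closure that forms the carbocycle and completes a 2,4-dioxa-3-silabicyclo[3.3.1]nonane. The closest known reaction types are the cycloalkylation of ester enolates with 1,5-dihalides and intramolecular bond formation through temporary silicon tethers, including silylene bridges over syn-1,3-diols. The only new stereocentre, C1, is controlled by the tether: O1 and O3 are joined through one silicon atom, so the carbocycle can close only with the C1–O1 bond cis and 1,3-diaxial to the C3–O3 bond, whichever C1 epimer of 8 is deprotonated. The step needs site selectivity in the first alkylation and cyclisation in preference to oligomerisation: the C2 iodide is reached through a six-membered transition state whereas the C6 iodide would need an eight-membered one, and high dilution with slow addition to excess base suppresses intermolecular alkylation. The trans-dioxolane holds C3 and C6 gauche about the C4–C5 bond and places O4 and O5 equatorial in the new chair, the silicon-containing ring can flatten to keep its inner isopropyl group away from the axial H5, and the tert-butyl ester together with the bulky silicon substituents disfavours Claisen condensation and attack at silicon.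

Step 6
Reactants: 9 tert-butyl 1,3-O-(diisopropylsilylene)-4,5-O-isopropylidenequinate
Product: 10 tert-butyl 1,3-O-(diisopropylsilylene)quinate
Conditions: AcOH/H2O (4:1), 25–40 °C
Reagents that add atoms: none
Why: Acid-catalysed acetal hydrolysis: the dioxolane is now trans-fused to a cyclohexane chair and strained, so it should open under conditions that the tert-butyl ester and the hindered silylene on a tertiary and a secondary oxygen tolerate; no stereocentre is affected.

Step 7
Reactants: 11 caffeic acid
Product: 13 (E)-3-[3,4-bis(tert-butyldimethylsilyloxy)phenyl]prop-2-enoic acid, via tris-silylated caffeate 12 (not isolated)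
Conditions: TBSCl (3.3 equiv), imidazole (7 equiv), DMF, rt; then AcOH/THF/H2O (3:1:1), rt
Reagents that add atoms: tert-butyldimethylsilyl chloride, CC(C)(C)[Si](C)(C)Cl
Why: Silylation of both phenols and the carboxyl group followed by selective hydrolysis of the far more labile silyl ester under mild aqueous acid is standard protection of caffeic acid and leaves the E double bond untouched.

Step 8
Reactants: 10 tert-butyl 1,3-O-(diisopropylsilylene)quinate; 13 (E)-3-[3,4-bis(tert-butyldimethylsilyloxy)phenyl]prop-2-enoic acid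
Product: 14 tert-butyl 5-O-[(E)-3,4-bis(tert-butyldimethylsilyloxy)cinnamoyl]-1,3-O-(diisopropylsilylene)quinate
Conditions: DCC (1.1 equiv), DMAP (0.1 equiv), CH2Cl2, −20 → 0 °C
Reagents that add atoms: none
Why: Steglich esterification: the equatorial O5–H, flanked by the C6 methylene, is more accessible than O4–H, which sits between C5 and the axial O3 carrying the Si(iPr)2 bridge, so one equivalent of acid at low temperature should acylate O5 selectively with the configuration at C5 and the E alkene retained.

Step 9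
Reactants: 14 tert-butyl 5-O-[(E)-3,4-bis(tert-butyldimethylsilyloxy)cinnamoyl]-1,3-O-(diisopropylsilylene)quinate; 15 Meldrum's acid
Product: 16 tert-butyl 5-O-[(E)-3,4-bis(tert-butyldimethylsilyloxy)cinnamoyl]-4-O-(carboxyacetyl)-1,3-O-(diisopropylsilylene)quinate
Conditions: toluene, 80 °C
Reagents that add atoms: none
Why: Alcoholysis of Meldrum's acid: the remaining O4–H opens the cyclic acylal on heating and acetone is lost, which gives the malonic half ester directly under neutral conditions that should neither move the caffeoyl group nor cleave the silicon protection.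

Step 10
Reactants: 16 tert-butyl 5-O-[(E)-3,4-bis(tert-butyldimethylsilyloxy)cinnamoyl]-4-O-(carboxyacetyl)-1,3-O-(diisopropylsilylene)quinate
Product: 18 5-O-caffeoyl-4-O-malonylquinic acid, via silylated diacid 17 (not isolated)
Conditions: TFA/CH2Cl2 (1:1), 0 °C → rt, evaporate; then HF·pyridine, THF/pyridine, 0 °C → rt; C18 chromatography (H2O/MeCN, 0.1% HCO2H)
Reagents that add atoms: none
Why: Acidolysis of the tert-butyl ester (loss of 2-methylpropene) followed by fluoride-driven Si–O cleavage of the silylene and both aryl silyl ethers keeps the medium acidic throughout, which should suppress migration of the malonyl group to the freed O3–H and loss of either ester; no stereocentre is involved.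

Compound list
1 | D-arabinitol | OC[C@@H](O)[C@@H](O)[C@@H](CO)O | starting material
2 | 1,5-di-O-(p-tolylsulfonyl)-D-arabinitol | Cc1ccc(cc1)S(=O)(=O)OC[C@@H](O)[C@@H](O)[C@H](O)COS(=O)(=O)c1ccc(C)cc1 | intermediate
3 | 2,3-O-isopropylidene-1,5-di-O-(p-tolylsulfonyl)-D-arabinitol (trans-dioxolane on the threo O2/O3 pair, 4-OH free) | Cc1ccc(cc1)S(=O)(=O)OC[C@@H](O)[C@H]1OC(C)(C)O[C@@H]1COS(=O)(=O)c1ccc(C)cc1 | intermediate
4 | 1,5-dideoxy-1,5-diiodo-2,3-O-isopropylidene-D-arabinitol | IC[C@@H](O)[C@H]1OC(C)(C)O[C@@H]1CI | intermediate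
5 | tert-butyl glycolate (tert-butyl 2-hydroxyacetate) | OCC(=O)OC(C)(C)C | starting material
6 | 4-O-[chloro(diisopropyl)silyl]-1,5-dideoxy-1,5-diiodo-2,3-O-isopropylidene-D-arabinitol | IC[C@@H](O[Si](Cl)(C(C)C)C(C)C)[C@H]1OC(C)(C)O[C@@H]1CI | intermediate
7 | 4-O-{[2-(tert-butoxy)-2-oxoethoxy]diisopropylsilyl}-1,5-dideoxy-1,5-diiodo-2,3-O-isopropylidene-D-arabinitol | IC[C@@H](O[Si](C(C)C)(C(C)C)OCC(=O)OC(C)(C)C)[C@H]1OC(C)(C)O[C@@H]1CI | intermediate
8 | tert-butyl 2,2-diisopropyl-6-[trans-5-(iodomethyl)-2,2-dimethyl-1,3-dioxolan-4-yl]-1,3,2-dioxasilinane-4-carboxylate (silinane C6 = arabinitol C4, dioxolane C4/C5 = arabinitol C3/C2, configurations as in 7; silinane C4 = quinic C1, both epimers) | CC(C)[Si]1(C(C)C)OC(C(=O)OC(C)(C)C)C[C@@H](O1)[C@H]2OC(C)(C)O[C@@H]2CI | intermediate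
9 | tert-butyl 1,3-O-(diisopropylsilylene)-4,5-O-isopropylidenequinate (O1 and O3 bridged on one face, trans-acetonide on O4/O5) | CC1(C)O[C@@H]2[C@H](O3)C[C@@](O[Si]3(C(C)C)C(C)C)(C(=O)OC(C)(C)C)C[C@H]2O1 | intermediate
10 | tert-butyl 1,3-O-(diisopropylsilylene)quinate (free 4,5-diol) | O[C@@H]1[C@H](O2)C[C@@](O[Si]2(C(C)C)C(C)C)(C(=O)OC(C)(C)C)C[C@H]1O | intermediate
11 | caffeic acid, (E)-3-(3,4-dihydroxyphenyl)prop-2-enoic acid | O=C(O)/C=C/c1ccc(O)c(O)c1 | starting material
12 | tert-butyldimethylsilyl (E)-3-[3,4-bis(tert-butyldimethylsilyloxy)phenyl]prop-2-enoate | CC(C)(C)[Si](C)(C)OC(=O)/C=C/c1ccc(O[Si](C)(C)C(C)(C)C)c(O[Si](C)(C)C(C)(C)C)c1 | intermediate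
13 | (E)-3-[3,4-bis(tert-butyldimethylsilyloxy)phenyl]prop-2-enoic acid | O=C(O)/C=C/c1ccc(O[Si](C)(C)C(C)(C)C)c(O[Si](C)(C)C(C)(C)C)c1 | intermediate
14 | tert-butyl 5-O-[(E)-3,4-bis(tert-butyldimethylsilyloxy)cinnamoyl]-1,3-O-(diisopropylsilylene)quinate (4-OH free) | O[C@@H]1[C@H](O2)C[C@@](O[Si]2(C(C)C)C(C)C)(C(=O)OC(C)(C)C)C[C@H]1OC(=O)/C=C/c1ccc(O[Si](C)(C)C(C)(C)C)c(O[Si](C)(C)C(C)(C)C)c1 | intermediate
15 | Meldrum's acid (2,2-dimethyl-1,3-dioxane-4,6-dione) | CC1(C)OC(=O)CC(=O)O1 | starting material
16 | tert-butyl 5-O-[(E)-3,4-bis(tert-butyldimethylsilyloxy)cinnamoyl]-4-O-(carboxyacetyl)-1,3-O-(diisopropylsilylene)quinate | O=C(O)CC(=O)O[C@@H]1[C@H](O2)C[C@@](O[Si]2(C(C)C)C(C)C)(C(=O)OC(C)(C)C)C[C@H]1OC(=O)/C=C/c1ccc(O[Si](C)(C)C(C)(C)C)c(O[Si](C)(C)C(C)(C)C)c1 | intermediate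
17 | 5-O-[(E)-3,4-bis(tert-butyldimethylsilyloxy)cinnamoyl]-4-O-(carboxyacetyl)-1,3-O-(diisopropylsilylene)quinic acid | O=C(O)CC(=O)O[C@@H]1[C@H](O2)C[C@@](O[Si]2(C(C)C)C(C)C)(C(=O)O)C[C@H]1OC(=O)/C=C/c1ccc(O[Si](C)(C)C(C)(C)C)c(O[Si](C)(C)C(C)(C)C)c1 | intermediate
18 | 5-O-caffeoyl-4-O-malonylquinic acid, (1S,3R,4R,5R)-4-[(carboxyacetyl)oxy]-5-{[(2E)-3-(3,4-dihydroxyphenyl)prop-2-enoyl]oxy}-1,3-dihydroxycyclohexane-1-carboxylic acid (quinic acid numbering) | O=C(O)CC(=O)O[C@@H]1[C@H](O)C[C@@](O)(C(=O)O)C[C@H]1OC(=O)/C=C/c1ccc(O)c(O)c1 | target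

Total step count: 10. Longest linear sequence: 9 steps (steps 1–6 and 8–10 from D-arabinitol); step 7 is a one-step side branch.

Steps most likely to fail

1. Step 5. The second ring closure may stall at the monocyclic stage because the bridged ring system is strained, the enolate may attack silicon or undergo silyl migration, or intermolecular alkylation may win. The fallback uses only known reactions, sets out from ditosylate 3 and returns at 9. O4 is silylated (TBSOTf, 2,6-lutidine) to give 4-O-(tert-butyldimethylsilyl)-2,3-O-isopropylidene-1,5-di-O-(p-tolylsulfonyl)-D-arabinitol F1. Corey–Seebach bis-alkylation of 1,3-dithiane (two metalation–alkylation cycles, n-BuLi, THF/HMPA; sulfonates are kept here because iodides would undergo lithium–iodine exchange) closes the carbocycle as the spiro-dithiane F2. MeI/CaCO3 in aqueous MeCN unmasks the 3-O-silyl-4,5-O-isopropylidene cyclohexanone F3. CH2=CHMgBr with CeCl3 should add from the equatorial side, away from the axial O3 substituent, to give the vinyl carbinol F4 with O1 axial and cis to O3. Bu4NF frees O3 to give the 1,3-diol F5, and iPr2Si(OTf)2 with 2,6-lutidine bridges O1 and O3 to give the vinyl silylene F6. RuCl3 (cat.)/NaIO4 cleaves the vinyl group to 1,3-O-(diisopropylsilylene)-4,5-O-isopropylidenequinic acid F7, and O-tert-butyl-N,N'-diisopropylisourea esterifies it to 9.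

2. Step 8. Discrimination between the vicinal O4–H and O5–H may be poor, with bis-acylation or acyl migration between them. The fallback sets out from diol 10 and returns at 14. Heating with Bu2SnO in toluene with removal of water gives the 4,5-O-dibutylstannylene acetal F8, in which the oxygen next to the axial O3 substituent (O4) is expected to be the reactive one, as in stannylene acylations of trans-diequatorial diols beside an axial oxygen. Chloroacetyl chloride at 0 °C then gives the 4-O-chloroacetate F9. The only free hydroxyl, O5–H, is esterified with 13 (DCC, DMAP) to give the 4-O-chloroacetyl-5-O-caffeoyl diester F10, and thiourea with 2,6-lutidine removes the chloroacetyl group to return 14.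

3. Step 9. Acylation of the hindered O4–H may be slow at a temperature where Meldrum's acid decomposes, and prolonged heating risks decarboxylation of the half ester or caffeoyl migration. The fallback sets out from 14 and returns at 17. DCC coupling with mono-tert-butyl malonate at 0 °C (acylketene pathway, no heating) gives the 4-O-(tert-butyl malonyl) ester F11, and both of its tert-butyl esters fall together in the TFA stage of step 10 to give 17.

Further compounds
F1 | step 5 | 4-O-(tert-butyldimethylsilyl)-2,3-O-isopropylidene-1,5-di-O-(p-tolylsulfonyl)-D-arabinitol | Cc1ccc(cc1)S(=O)(=O)OC[C@@H](O[Si](C)(C)C(C)(C)C)[C@H]1OC(C)(C)O[C@@H]1COS(=O)(=O)c1ccc(C)cc1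
F2 | step 5 | 1,3-dithiane ketal of the 3-O-(tert-butyldimethylsilyl)-4,5-O-isopropylidene cyclohexanone (O3, O4, O5 as in 9) | CC1(C)O[C@@H]2[C@H](O[Si](C)(C)C(C)(C)C)CC3(SCCCS3)C[C@H]2O1
F3 | step 5 | 3-(tert-butyldimethylsilyloxy)-4,5-(isopropylidenedioxy)cyclohexan-1-one (O3 cis to O4, O4 trans to O5, as in 9) | CC1(C)O[C@@H]2[C@H](O[Si](C)(C)C(C)(C)C)CC(=O)C[C@H]2O1
F4 | step 5 | 1-ethenyl-3-(tert-butyldimethylsilyloxy)-4,5-(isopropylidenedioxy)cyclohexan-1-ol (O1 cis to O3) | CC1(C)O[C@@H]2[C@H](O[Si](C)(C)C(C)(C)C)C[C@@](O)(C=C)C[C@H]2O1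
F5 | step 5 | 1-ethenyl-4,5-(isopropylidenedioxy)cyclohexane-1,3-diol (O1 cis to O3) | CC1(C)O[C@@H]2[C@H](O)C[C@@](O)(C=C)C[C@H]2O1
F6 | step 5 | 1,3-O-(diisopropylsilylene) derivative of F5 (vinyl in place of the carboxyl group of 9) | CC1(C)O[C@@H]2[C@H](O3)C[C@@](O[Si]3(C(C)C)C(C)C)(C=C)C[C@H]2O1
F7 | step 5 | 1,3-O-(diisopropylsilylene)-4,5-O-isopropylidenequinic acid | CC1(C)O[C@@H]2[C@H](O3)C[C@@](O[Si]3(C(C)C)C(C)C)(C(=O)O)C[C@H]2O1
F8 | step 8 | tert-butyl 4,5-O-(dibutylstannylene)-1,3-O-(diisopropylsilylene)quinate | CCCC[Sn]1(CCCC)O[C@@H]2[C@H](O3)C[C@@](O[Si]3(C(C)C)C(C)C)(C(=O)OC(C)(C)C)C[C@H]2O1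
F9 | step 8 | tert-butyl 4-O-(chloroacetyl)-1,3-O-(diisopropylsilylene)quinate | O=C(CCl)O[C@@H]1[C@H](O2)C[C@@](O[Si]2(C(C)C)C(C)C)(C(=O)OC(C)(C)C)C[C@H]1O
F10 | step 8 | tert-butyl 5-O-[(E)-3,4-bis(tert-butyldimethylsilyloxy)cinnamoyl]-4-O-(chloroacetyl)-1,3-O-(diisopropylsilylene)quinate | O=C(CCl)O[C@@H]1[C@H](O2)C[C@@](O[Si]2(C(C)C)C(C)C)(C(=O)OC(C)(C)C)C[C@H]1OC(=O)/C=C/c1ccc(O[Si](C)(C)C(C)(C)C)c(O[Si](C)(C)C(C)(C)C)c1
F11 | step 9 | tert-butyl 5-O-[(E)-3,4-bis(tert-butyldimethylsilyloxy)cinnamoyl]-4-O-[3-(tert-butoxy)-3-oxopropanoyl]-1,3-O-(diisopropylsilylene)quinate | CC(C)(C)OC(=O)CC(=O)O[C@@H]1[C@H](O2)C[C@@](O[Si]2(C(C)C)C(C)C)(C(=O)OC(C)(C)C)C[C@H]1OC(=O)/C=C/c1ccc(O[Si](C)(C)C(C)(C)C)c(O[Si](C)(C)C(C)(C)C)c1
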